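**Plan**
- Target: oxacyclohentriacontan-2-one, a single 31-membered ring made of the ring oxygen, the carbonyl carbon C1 and the unbranched chain C2–C30 (29 CH2). It has no stereocentre, so the whole difficulty is the large ring.
- Retrosynthetic cuts, in order: first C9–C10, carried as a C9=C10 alkene and opened by ring-closing olefin metathesis; then C19–C20, a copper-catalysed alkyl–alkyl coupling; last the ester C1–O bond.
- Forward: dec-9-enoic acid (1) and 11-bromoundecan-1-ol (2) are joined as bromo ester 3. 11-Bromoundec-1-ene (4) is attached through its Grignard reagent (5) to give the C32 diene ester 6. The only ring is closed at C9=C10 with loss of ethene (7), and hydrogenation gives the target (8).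
- Enabling feature: C9–C10 lies in a plain polymethylene loop, seven CH2 groups (C2–C8) from the carbonyl C1 and twenty (C11–C30) from the ring oxygen. It can therefore be carried at the alkene oxidation level, remote from the ester, and both halves derive from commercial C10 and C11 ω-functionalised chains.
- Stereochemistry: none to set; the E/Z geometry created in the ring closure is deleted by the hydrogenation.

Key step: step 3

Step 1
Reactants: 1 dec-9-enoic acid; 2 11-bromoundecan-1-ol
Product: 3 11-bromoundecyl dec-9-enoate
Conditions: DCC (1.1 equiv), DMAP (0.1 equiv), CH2Cl2, 0 °C to rt
Reagents that add atoms: none
Why: Steglich esterification, in which DCC activates 1 as the O-acylisourea and DMAP relays the acyl group to the unhindered primary alcohol of 2, while the terminal alkene and the primary bromide should be inert under these neutral conditions.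

Step 2
Reactants: 3 11-bromoundecyl dec-9-enoate; 4 11-bromoundec-1-ene
Product: 6 docos-21-en-1-yl dec-9-enoate, via undec-10-en-1-ylmagnesium bromide 5 (not isolated)
Conditions: 4, Mg, THF, 40 °C; then slow addition (1.2 equiv) to 3, Li2CuCl4 (3 mol%), NMP (4 equiv), THF, 0 °C
Reagents that add atoms: none
Why: Kochi-type copper-catalysed alkyl–alkyl cross-coupling of a primary Grignard reagent with a primary alkyl bromide forms C19–C20; with NMP as co-solvent and slow addition at 0 °C the cuprate substitution at C–Br should outrun addition to the ester carbonyl, a tolerance established for ω-bromo esters, and the two terminal alkenes are spectators.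

Step 3
Reactants: 6 docos-21-en-1-yl dec-9-enoate
Product: 7 oxacyclohentriacont-10-en-2-one (mixture of E and Z isomers)
Conditions: RuCl2(=CHPh)(PCy3)(H2IMes) (second-generation Grubbs catalyst, 5 mol%), 1,4-benzoquinone (10 mol%), CH2Cl2, reflux, syringe-pump addition of 6 to a final 2 mM, Ar sparge
Reagents that add atoms: none
Why: The ruthenium benzylidene initiates at either terminal vinyl group to give a ruthenium alkylidene, which undergoes intramolecular [2+2] cycloaddition with the other vinyl group, and cycloreversion of the ruthenacyclobutane releases ethene and forms the C9=C10 bond (Chauvin mechanism). The closest known reaction type is ring-closing olefin metathesis of ω-alkenyl ω-alkenoates to large-ring unsaturated lactones. The 31-membered ring is closed head-to-tail between the two chain termini as a strain-free large ring, so closure is governed by entropy and by the ring–chain equilibrium and not by any small-ring stereoelectronic rule. No stereocentre is created, and the only open element, the E/Z geometry of C9=C10, is erased in step 4. The selectivity needed is cyclisation over acyclic diene metathesis oligomerisation; it should be secured by slow addition at millimolar concentration with removal of ethene, by the reversibility of metathesis, which cuts oligomers back to the ring at high dilution, and by the position of both alkenes seven and twenty CH2 groups from the ester, too far for a ruthenium–carbonyl chelate to sequester the carbene. 1,4-Benzoquinone is added to suppress ruthenium hydride-mediated double-bond migration, which would otherwise lead to ring-contracted homologues.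

Step 4
Reactants: 7 oxacyclohentriacont-10-en-2-one (mixture of E and Z isomers)
Product: 8 oxacyclohentriacontan-2-one
Conditions: H2 (1 atm), 10% Pd/C, EtOAc, rt
Reagents that add atoms: none
Why: Heterogeneous catalytic hydrogenation saturates the isolated disubstituted C9=C10 alkene of both geometric isomers while the lactone is inert, so the E/Z mixture should converge on the single achiral target.

**Compound list**
1 | dec-9-enoic acid | C=CCCCCCCCC(=O)O | starting material
2 | 11-bromoundecan-1-ol | OCCCCCCCCCCCBr | starting material
3 | 11-bromoundecyl dec-9-enoate | C=CCCCCCCCC(=O)OCCCCCCCCCCCBr | intermediate
4 | 11-bromoundec-1-ene | C=CCCCCCCCCCBr | starting material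
5 | undec-10-en-1-ylmagnesium bromide (formed in the flask, not isolated) | C=CCCCCCCCCC[Mg]Br | intermediate
6 | docos-21-en-1-yl dec-9-enoate | C=CCCCCCCCC(=O)OCCCCCCCCCCCCCCCCCCCCC=C | intermediate
7 | oxacyclohentriacont-10-en-2-one, mixture of E and Z isomers (geometry left undefined on purpose) | O=C1CCCCCCCC=CCCCCCCCCCCCCCCCCCCCCO1 | intermediate
8 | oxacyclohentriacontan-2-one (triacontan-30-olide; achiral, no stereocentre) | O=C1CCCCCCCCCCCCCCCCCCCCCCCCCCCCCO1 | target

**Step count and risks**
Total step count: 4. Longest linear sequence: 4 steps (1 or 2 → 3 → 6 → 7 → 8); compound 4 enters in step 2 through the Grignard reagent 5 made in the same flask.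

Steps most likely to fail:

1. Step 3 (ring closure). The processes at risk are intermolecular metathesis, which builds oligomers in place of the ring, and ruthenium hydride-induced double-bond migration followed by metathesis, which deletes CH2 units and gives ring-contracted homologues that can no longer be separated after hydrogenation. The fallback changes the bond-forming event at the same two carbons from alkene metathesis to reductive carbonyl coupling; it sets out from 6 and comes back at 7. Ozonolysis of both vinyl groups of 6 (O3, CH2Cl2, −78 °C; then PPh3) should give the dialdehyde 21-oxohenicosyl 9-oxononanoate F1, whose formyl carbons are C9 and C10. Intramolecular McMurry coupling of this dialdehyde (TiCl3(DME)1.5, Zn(Cu), DME, reflux, syringe-pump addition) should join them to give 7 as an E/Z mixture. No metal hydride is involved, so the chain length cannot change, and the ester should survive because aldehyde coupling on low-valent titanium is much faster than ester coupling.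

2. Step 2 (chain extension). The process at risk is addition of the Grignard reagent to the ester carbonyl, together with homocoupling, in competition with the copper-catalysed substitution. The fallback removes the electrophilic carbonyl from the coupling step by making the C22 alcohol first; it sets out from 2 and comes back at 6. Protection of 2 (3,4-dihydro-2H-pyran, PPTS, CH2Cl2, rt) should give 2-[(11-bromoundecyl)oxy]tetrahydro-2H-pyran F2. Coupling with the Grignard reagent 5 (Li2CuCl4 cat., THF, −10 °C to rt) should give 2-(docos-21-en-1-yloxy)tetrahydro-2H-pyran F3. Acetal cleavage (PPTS, MeOH, 50 °C) should give docos-21-en-1-ol F4, and Steglich esterification of this alcohol with 1 (DCC, DMAP, CH2Cl2) should give 6.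

3. Step 4 (hydrogenation). The process at risk is incomplete hydrogen uptake through poisoning of the palladium surface by ruthenium or phosphine residues carried over from step 3, leaving alkene that co-elutes with the product. The fallback replaces heterogeneous catalysis by a metal-free, stoichiometric hydrogen transfer; it sets out from 7 and comes back at 8. Diimide generated in the flask (2-nitrobenzenesulfonyl hydrazide, Et3N, CH2Cl2, rt) should reduce the unhindered disubstituted alkene by concerted syn transfer of H2. It is insensitive to catalyst poisons and leaves the lactone untouched. This fallback makes no compound outside the list: none F0.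

**Further compounds**
F1 | step 3 | 21-oxohenicosyl 9-oxononanoate | O=CCCCCCCCC(=O)OCCCCCCCCCCCCCCCCCCCCC=O
F2 | step 2 | 2-[(11-bromoundecyl)oxy]tetrahydro-2H-pyran (racemic at the acetal carbon) | BrCCCCCCCCCCCOC1CCCCO1
F3 | step 2 | 2-(docos-21-en-1-yloxy)tetrahydro-2H-pyran (racemic at the acetal carbon) | C=CCCCCCCCCCCCCCCCCCCCCOC1CCCCO1
F4 | step 2 | docos-21-en-1-ol | C=CCCCCCCCCCCCCCCCCCCCCO
F0 | step 4 | none | none
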